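The meeting opened on what stayed constant between two earlier runs, in which a solid substrate dissolves into starting material that goes on to target and isomer of the product B: in mM rather than percent, target at 2.50 h stood at 3.52 mM in cedar and 3.48 mM in larch, although the charges differed.

| flask | solid substrate | remark | time |
|---|---|---|---|
| cedar | 13 mM | run made earlier |  |
| larch | 30 mM | run made earlier |  |
| flask | 20 mM |  | 4.0 h |

| run | time / h | target / % | isomer of the product B / % |
|---|---|---|---|
| cedar | 0.200 | 1.5 | 0 |
| cedar | 0.667 | 6.7 | 0.4 |
| cedar | 1.00 | 11.2 | 1.0 |
| cedar | 2.00 | 23.0 | 5.9 |
| cedar | 2.50 | 27.1 | 8.2 |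
| cedar | 3.00 | 28.2 | 9.8 |
| larch | 0.500 | 1.6 | 0.1 |
| larch | 1.00 | 5.1 | 1.1 |
| larch | 1.50 | 7.9 | 1.6 |
| larch | 2.00 | 10.2 | 2.6 |
| larch | 2.50 | 11.6 | 3.8 |
| larch | 3.00 | 13.9 | 3.7 |

(readings scatter by 0.5 percentage points)

- solid substrate is a solid; its amount is given per volume of the solution
- what was read earlier has a scatter of 0.5 percentage points, one standard deviation
- at the start none of the solid substrate is in solution
- starting material means what is dissolved; the solid is not counted in it

1. concentration of target at 4.0 h, in mM
2. concentration of isomer of the product B at 4.0 h, in mM
3. concentration of starting material at 4.0 h, in mM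

The kineticist argued that while solid lies in a flask the charge does not enter the concentrations, so that flasks share one curve until their solid is gone. The process chemist replied that cedar leaves that curve, with 3.67 mM of target at 3.00 h against 4.17 mM in larch, and she took its 13 mM to have become the limiting reagent at about 2.75 h, midway between those readings. The secretary's own reckoning divides that charge by that time for a mean uptake u = 4.73 mM/h, and for the new flask's 20 mM gives the solid lifetime, charge over uptake, τ = 4.23 h, which is longer than the asked time, though the same division taken at each of the two bracketing readings gives 3.85 h and 4.62 h, an estimate on either side of that time; the secretary therefore expected solid still present, narrowly.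

The forecast gave 5.1 mM of target, 1.9 mM of isomer of the product B and 8 mM of starting material, holding that “solid remains at 4 h”.

The flask gives 4.92 mM, 1.73 mM and 7.04 mM respectively.

    starting material ⇌ target (K = 0.880, k = 2.50 × 10⁻⁴ /s)
    target ⇌ isomer of the product A (K = 0.480, k = 7.40 × 10⁻⁴ /s)
    isomer of the product A ⇌ isomer of the product B (K = 0.870, k = 2.50 × 10⁻⁴ /s)
    isomer of the product B ⇌ starting material (k = 4.50 × 10⁻⁵ /s)
    2 starting material → homo dimer (k = 0.00220 /M/s)
    solid substrate ⇌ starting material, rate k6*(cs6 - [starting material]) while solid is left; crystals form when [starting material] > cs6 (solubility = 9.40 mM, k = 3.10 × 10⁻⁴ /s)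

At 4.00 h the flask still held 10.3 % of its solid, inside τ = 4.23 h. The same reckoning on the neighbouring flask charged with 34 mM gives a lifetime of 7.19 h, longer than the 4.00 h of its reading. That flask reads 4.92 mM of target, 1.73 mM of isomer of the product B and 7.04 mM of starting material, the values of the 20 mM flask, with 47.2 % of its charge still undissolved.

(The data are calculated with made-up constants; scatter was added.)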